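**The vessel.** The closed, stirred vessel holds starting complex, incoming ligand and leaving ligand. The amount of complex with one exchanged is wanted after 2.5 d.

| setting | Tuesday's | Saturday's | ochre | red | teal |
|---|---|---|---|---|---|
| starting complex | 0.077 M | 0.077 M | 0.077 M | 0.077 M | 0.077 M |
| incoming ligand | 1.1 equiv | 1.4 equiv | 1.00 equiv | 1.20 equiv | 1.50 equiv |
| leaving ligand | 2 equiv | 2 equiv | 2.00 equiv | 2.00 equiv | 2.00 equiv |
| remark | run made earlier | run made earlier |  |  |  |
| time |  |  | 2.5 d | 2.5 d | 2.5 d |

| run | time / h | complex with one exchanged / % | starting complex / % |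
|---|---|---|---|
| Tuesday's | 2.50 | 20.4 | 80.2 |
| Tuesday's | 5.00 | 30.2 | 67.6 |
| Tuesday's | 8.00 | 36.5 | 60.9 |
| Tuesday's | 15.0 | 47.3 | 48.1 |
| Tuesday's | 30.0 | 59.2 | 34.6 |
| Saturday's | 6.00 | 39.6 | 58.2 |
| Saturday's | 12.0 | 52.2 | 44.0 |
| Saturday's | 20.0 | 60.2 | 32.2 |
| Saturday's | 25.0 | 63.7 | 27.7 |
| Saturday's | 30.0 | 66.7 | 23.7 |

(readings scatter by 0.5 percentage points)

- a reading or a percentage of complex with one exchanged counts all its forms, free or not

- how much complex with one exchanged is there at the end, in percent of the starting complex charged: for each flask in turn (ochre, red, teal)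

**Two runs.** The rate of fall of starting complex should follow c(incoming ligand). As a working reckoning that counts the first exchange as its one use, incoming ligand left, as a fraction of the starting complex charged, is taken as the excess charged plus the starting complex remaining. From 15.0 h to 30.0 h, Tuesday's run falls logarithmically at 0.0220 h⁻¹ with 0.514 left. From 20.0 h to 30.0 h, Saturday's run falls at 0.0306 h⁻¹ with 0.679 left. The falls differ by a factor of 1.39 and the ligand by 1.32, so the order in this ligand reads as one. Dividing gives 0.0428 h⁻¹ and 0.0451 h⁻¹. Their mean, 0.0439 h⁻¹, is the ligand-scaled fall: the logarithmic fall of starting complex per unit of reckoned ligand left, with starting complex and leaving ligand charged as here.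

**The early stretch.** Tuesday's opening stretch gives 0.0815 h⁻¹, about twice the late value. The two late stretches agree and the asked time lies beyond them, so the early figure is set aside.

**The reckoning.** A straight line in the charge through the two runs, interpolating for red and extrapolating for ochre and teal, puts starting complex at 30.0 h at 38.2%, 31.0% and 20.1% in ochre, red and teal. Integrating the ligand-scaled fall over the remaining 30.0 h leaves 25.4%, 17.5% and 8.70%. The readings at 30.0 h sum short of the charge by 6.20% on Tuesday and 9.60% on Saturday. As a guess, the gap, drawn along the same line, grows by half again. Complex with one exchanged then comes to 67.0%, 71.5% and 75.2%.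

**The forecast.** The forecast, with “Remaining starting complex is about 29, 21 and 14%”, gives 65%, 70% and 72%, lower than this reckoning in each flask.

**The result.** The flasks give 64.3%, 70.4% and 75.3%.

    complex with one exchanged + incoming ligand → leaving ligand + complex with two exchanged (k = 0.350 M⁻¹ h⁻¹)
    leaving ligand + complex with one exchanged → side product (k = 0.0130 M⁻¹ h⁻¹)
    incoming ligand ⇌ dormant form (K = 1.00, k = 0.120 h⁻¹)
    starting complex + incoming ligand → leaving ligand + complex with one exchanged (k = 1.40 M⁻¹ h⁻¹)
    crystals ⇌ complex with one exchanged, rate k5*(cs5 - [complex with one exchanged]) while solid is left; crystals form when [complex with one exchanged] > cs5 (solubility = 14.0 mM, k = 0.420 h⁻¹)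

In ochre, starting complex fell from 38.8% at 1.25 d to 26.4% at 2.50 d, a ligand-scaled fall, with ligand reckoned as before, of 0.0395 h⁻¹. At the end of ochre, the half-life of dissolved complex with one exchanged by the second exchange was 12 d, long against 2.5 d; ochre then held 6.33% complex with two exchanged and 3.06% side product, and crystals made up 45.6% of the starting complex charged, counted within the 64.3%. In teal, starting complex went from 21.2% to 9.25% over the same times, a ligand-scaled fall, reckoned the same way, of 0.0424 h⁻¹.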